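The route disconnects ring B at C9–C10 and C5=C6, so that ring A of the target (C4 gem-dimethyl, C5, C10 with its methyl) is recognised as intact 2,2,6-trimethylcyclohexanone. Because C4 is quaternary, its imine with (R)-1-phenylethylamine can tautomerise to one enamine only, in which the racemic C10 becomes planar. Michael addition to methyl (E)-4-oxopent-2-enoate and aldol condensation then create the C10 quaternary centre and C9 and close ring B as an enone ester in one operation. The precursor is that chiral imine. Afterwards the enone is saturated to the trans-decalin, C11 becomes a vinyl group, C8 is carboxylated, the C7 oxygen leaves by syn-elimination, and the side chain is attached by B-alkyl Suzuki coupling.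

Key step: step 2

Remark on notation: locants are labdane-type (decalin C1–C10, ring A = C1–C5/C10, ring B = C5–C10; C11 on C9; side chain C12–C16); α is the face of the C10 methyl group, so H-5 and H-9 are β and the C9 substituent is α (equatorial) throughout.
Assumption: the sense of induction of the (R)-amine is taken from the 2-methylcyclohexanone series; should it prove opposite, (S)-1-phenylethylamine is used and nothing else changes.
Remark on C9: an equatorial preference of the C9 ester cannot be relied on in the enone, because C5 and C7 are sp2 and offer no syn-axial hydrogens. C9 is therefore set kinetically in step 2 and secured thermodynamically at the ketal aldehyde in step 6.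

Step 1
Reactants: 1 2,2,6-trimethylcyclohexanone (racemic); 2 (R)-1-phenylethylamine
Product: 3 (R)-1-phenylethyl imine of 2,2,6-trimethylcyclohexanone (both ring epimers, C=N isomers), used crude
Conditions: TiCl4 (0.55 equiv), Et3N, toluene, 0 → 80 °C
Reagents that add atoms: none
Why: Lewis-acid-mediated imine condensation, in which TiCl4 activates the hindered carbonyl group and binds the water formed; no stereocentre has to be controlled because the ring carbon bearing the single methyl group becomes trigonal in step 2.

Step 2
Reactants: 3 chiral imine; 4 methyl (E)-4-oxopent-2-enoate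
Product: 9 enone ester methyl (1R,8aS)-5,5,8a-trimethyl-3-oxo-1,2,3,5,6,7,8,8a-octahydronaphthalene-1-carboxylate, via enamine tautomer 5 (not isolated), via Michael adduct imine 6 (not isolated), via diketo ester 7 (not isolated), via ketol 8 (not isolated)
Conditions: 4 (1.2 equiv), THF, 20 → 45 °C; AcOH/H2O/THF, 40 °C; then TsOH·H2O (cat.), toluene, reflux with azeotropic removal of water
Reagents that add atoms: none
Why: Imine 3 equilibrates with the only possible secondary enamine 5 (C4 carries no hydrogen), in which C10 is trigonal, so both enantiomers of 1 feed one nucleophile; 5 adds to the alkene carbon of 4 that is β to the ketone through a compact aza-ene-type transition state with transfer of the N–H hydrogen to the carbon α to the ketone, giving imine 6, which is hydrolysed to 7. The closest known chemistry is the deracemising Michael addition of chiral imines of 2-substituted cyclanones, followed by an acid-catalysed Robinson-type aldol condensation. Ring B closes by 6-(enolendo)-exo-trig aldol addition of the C6 enol of 7 to the C5 carbonyl, and loss of water from ketol 8 gives the C5=C6 enone. C10 is controlled by the stereocentre of the auxiliary, the acceptor approaching the enamine face anti to its phenyl group; C9 is controlled by the endo placement of the ketone in that transition state together with the E geometry of 4, which puts the ester anti to C5, that is equatorial in ring B. The step needs attack β to the ketone and not β to the ester, secured because the ketone is the stronger activating group and the one engaged in the hydrogen transfer, and a single aldol mode, secured because C5 has no α-hydrogen and only the C6 enol can close a six-membered ring. Acid is chosen over alkoxide for the condensation so that retro-Michael cleavage, Claisen closure onto the ester and scrambling at C9 are avoided.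

Step 3
Reactants: 9 enone ester
Product: 10 trans-keto ester: methyl 4,4,10-trimethyl-7-oxo-trans-decalin-9α-carboxylate (5β-H, 10α-CH3)
Conditions: H2 (3 atm), 10% Pd/C, EtOAc, 25 °C
Reagents that add atoms: none
Why: Heterogeneous catalytic hydrogenation of the enone C5=C6 bond, with hydrogen delivered to the β face because the α face is screened by the axial C10 and C4 methyl groups, so that H-5 ends up trans to the C10 methyl (trans-decalone) while ketone and ester stay untouched.

Step 4
Reactants: 10 trans-keto ester
Product: 11 ketal ester: 7,7-ethylenedioxy ketal (spiro-1,3-dioxolane at C7) of 10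
Conditions: ethylene glycol, TsOH·H2O (cat.), toluene, reflux with azeotropic removal of water
Reagents that add atoms: ethylene glycol OCCO
Why: Acid-catalysed ketalisation of the unhindered C7 ketone, which protects it through steps 5–7 and makes a C9-axial substituent clearly unfavourable (syn-diaxial to a ketal oxygen) for the equilibration in step 6.

Step 5
Reactants: 11 ketal ester
Product: 12 ketal alcohol: 9α-hydroxymethyl (C11 primary alcohol) analogue of 11
Conditions: LiAlH4, THF, 0 °C; aqueous NaOH work-up
Reagents that add atoms: none
Why: Hydride reduction of the ester to the primary alcohol with LiAlH4, towards which the dioxolane is inert.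

Step 6
Reactants: 12 ketal alcohol
Product: 13 ketal aldehyde: 9α-formyl (equatorial) analogue of 11
Conditions: (COCl)2, DMSO, CH2Cl2, −78 °C; Et3N, −78 → 20 °C; then DBU (0.2 equiv), 20 °C
Reagents that add atoms: none
Why: Swern oxidation stops at the aldehyde and the closing hold with DBU equilibrates the enolisable C9 centre to the equatorial aldehyde (H-9 trans-diaxial to the C10 methyl), so that any C9 epimer carried from step 2 converges here.

Step 7
Reactants: 13 ketal aldehyde
Product: 15 vinyl ketone 9α-ethenyl-4,4,10-trimethyl-trans-decalin-7-one, via vinyl ketal 14 (not isolated)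
Conditions: Ph3PCH3Br, KOtBu, THF, 0 → 20 °C; then 1 M HCl, THF, 20 °C
Reagents that add atoms: methyltriphenylphosphonium bromide C[P+](c1ccccc1)(c1ccccc1)c1ccccc1.[Br-]; water O
Why: Wittig methylenation of the aldehyde adds C12 and fixes C9 for good, and dilute acid then hydrolyses the dioxolane (acetal hydrolysis) without touching the monosubstituted alkene.

Step 8
Reactants: 15 vinyl ketone
Product: 16 β-keto ester: methyl 9α-ethenyl-4,4,10-trimethyl-7-oxo-trans-decalin-8β-carboxylate (keto form; enol tautomer in equilibrium)
Conditions: NaH (2.2 equiv), (MeO)2CO, MeOH (cat.), THF, reflux; aq. HCl quench, 0 °C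
Reagents that add atoms: dimethyl carbonate COC(=O)OC
Why: Crossed Claisen condensation (C-methoxycarbonylation) under equilibrating conditions, which should settle on the C8 β-keto ester enolate because a C6 ester would be pressed against the equatorial C4 methyl group, the C8 ester then resting equatorial and trans to the C9 vinyl group since the axial position is syn-diaxial to the C10 methyl.

Step 9
Reactants: 16 β-keto ester
Product: 17 hydroxy ester: methyl 9α-ethenyl-7α-hydroxy-4,4,10-trimethyl-trans-decalin-8β-carboxylate (OH, ester and vinyl all equatorial)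
Conditions: NaBH4, MeOH, −20 °C
Reagents that add atoms: none
Why: Borohydride reduction of the ketone of the β-keto ester, in which axial hydride delivery on the β face (only H-5 and H-9 are syn-axial there) should give the equatorial 7α-alcohol trans to the ester, any 7β-epimer being separable here.

Step 10
Reactants: 17 hydroxy ester
Product: 18 mesylate: 7α-methanesulfonyloxy analogue of 17
Conditions: MsCl, Et3N, CH2Cl2, −10 °C
Reagents that add atoms: methanesulfonyl chloride CS(=O)(=O)Cl
Why: Sulfonylation of the secondary alcohol to the mesylate at low temperature, where the equatorial leaving group has no antiperiplanar hydrogen and so resists elimination.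

Step 11
Reactants: 18 mesylate
Product: 19 selenide: methyl 9α-ethenyl-7β-(phenylselanyl)-4,4,10-trimethyl-trans-decalin-8β-carboxylate (Se axial)
Conditions: (PhSe)2, NaBH4, EtOH/THF, 0 → 50 °C
Reagents that add atoms: diphenyl diselenide c1ccccc1[Se][Se]c1ccccc1
Why: SN2 displacement by the soft and weakly basic selenolate, whose inversion places selenium axial on the β face of C7, cis to the C8 ester and anti to H-8.

Step 12
Reactants: 19 selenide
Product: 21 diene ester methyl (1R,2S,4aR,8aS)-1-ethenyl-5,5,8a-trimethyl-1,2,4a,5,6,7,8,8a-octahydronaphthalene-2-carboxylate, via selenoxide 20 (not isolated)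
Conditions: NaIO4, NaHCO3, THF/MeOH/H2O, 0 → 25 °C
Reagents that add atoms: none
Why: Selenoxide syn-elimination, in which the axial 7β-selenoxide can reach only the cis hydrogen on C6 because H-8 is trans-diaxial to it, so the C6=C7 alkene forms out of conjugation and C8 keeps its configuration.

Step 13
Reactants: 22 methyl 4-hydroxybut-2-ynoate
Product: 23 methyl (Z)-4-hydroxy-3-iodobut-2-enoate
Conditions: NaI, AcOH, 70 °C
Reagents that add atoms: sodium iodide [Na+].[I-]
Why: Conjugate hydroiodination of the ynoate (iodide adds at the β-carbon and the proton enters anti to it), giving the Z iodoenoate whose hydroxymethyl group is trans to the ester and cannot lactonise.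

Step 14
Reactants: 21 diene ester; 23 methyl (Z)-4-hydroxy-3-iodobut-2-enoate
Product: 25 hydroxy diester (16-hydroxy precursor of the target; 13E), via B-alkyl-9-BBN 24 (not isolated)
Conditions: 9-BBN, THF, 0 → 25 °C; then 23, PdCl2(dppf) (5 mol%), AsPh3, Cs2CO3, DMF/H2O, 25 °C
Reagents that add atoms: none
Why: Anti-Markovnikov hydroboration of the monosubstituted alkene with 9-BBN, which spares the hindered ring alkene and the ester, followed by B-alkyl Suzuki–Miyaura coupling that forms C12–C13 with retention of the alkene geometry of 23.

Step 15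
Reactants: 25 hydroxy diester
Product: 26 target, methyl (1R,2S,4aR,8aS)-1-[(3E)-3-(acetoxymethyl)-5-methoxy-5-oxopent-3-en-1-yl]-5,5,8a-trimethyl-1,2,4a,5,6,7,8,8a-octahydronaphthalene-2-carboxylate
Conditions: Ac2O, pyridine, DMAP (cat.), CH2Cl2, 0 °C
Reagents that add atoms: acetic anhydride CC(=O)OC(C)=O
Why: DMAP-catalysed acylation (esterification) of the primary allylic alcohol under mild, non-enolising conditions, which completes the target without moving the C6=C7 bond.

Compound list
1 | 2,2,6-trimethylcyclohexan-1-one (racemic) | CC1CCCC(C)(C)C1=O | starting material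
2 | (R)-1-phenylethylamine | C[C@@H](N)c1ccccc1 | starting material
3 | (1R)-1-phenyl-N-(2,2,6-trimethylcyclohexylidene)ethan-1-amine (both ring epimers, C=N isomers) | CC1CCCC(C)(C)C1=N[C@H](C)c1ccccc1 | intermediate
4 | methyl (E)-4-oxopent-2-enoate | COC(=O)/C=C/C(C)=O | starting material
5 | 2,6,6-trimethyl-N-[(1R)-1-phenylethyl]cyclohex-1-en-1-amine (secondary enamine tautomer of 3) | CC1=C(N[C@H](C)c2ccccc2)C(C)(C)CCC1 | intermediate
6 | methyl (2R)-4-oxo-2-[(1S)-1,3,3-trimethyl-2-{[(1R)-1-phenylethyl]imino}cyclohexyl]pentanoate (Michael adduct imine) | COC(=O)[C@H](CC(C)=O)[C@]1(C)CCCC(C)(C)C1=N[C@H](C)c1ccccc1 | intermediate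
7 | methyl (2R)-4-oxo-2-[(1S)-1,3,3-trimethyl-2-oxocyclohexyl]pentanoate (diketo ester) | COC(=O)[C@H](CC(C)=O)[C@]1(C)CCCC(C)(C)C1=O | intermediate
8 | methyl (1R,8aS)-4a-hydroxy-5,5,8a-trimethyl-3-oxodecahydronaphthalene-1-carboxylate (ketol; carbinol configuration at C5 not defined) | COC(=O)[C@@H]1CC(=O)CC2(O)C(C)(C)CCC[C@@]12C | intermediate
9 | methyl (1R,8aS)-5,5,8a-trimethyl-3-oxo-1,2,3,5,6,7,8,8a-octahydronaphthalene-1-carboxylate (Δ5-7-ketone, C9 ester α, equatorial) | COC(=O)[C@@H]1CC(=O)C=C2C(C)(C)CCC[C@@]12C | intermediate
10 | methyl 4,4,10-trimethyl-7-oxo-trans-decalin-9α-carboxylate (5β-H, 9β-H, 10α-CH3) | COC(=O)[C@@H]1CC(=O)C[C@@H]2C(C)(C)CCC[C@@]12C | intermediate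
11 | 7,7-ethylenedioxy ketal of 10 (spiro-1,3-dioxolane at C7; stereocentres as in 10) | COC(=O)[C@@H]1CC2(OCCO2)C[C@@H]3C(C)(C)CCC[C@@]13C | intermediate
12 | ketal alcohol: 9α-hydroxymethyl-7,7-ethylenedioxy-4,4,10-trimethyl-trans-decalin | OC[C@@H]1CC2(OCCO2)C[C@@H]3C(C)(C)CCC[C@@]13C | intermediate
13 | ketal aldehyde: 9α-formyl-7,7-ethylenedioxy-4,4,10-trimethyl-trans-decalin (CHO equatorial) | O=C[C@@H]1CC2(OCCO2)C[C@@H]3C(C)(C)CCC[C@@]13C | intermediate
14 | vinyl ketal: 9α-ethenyl-7,7-ethylenedioxy-4,4,10-trimethyl-trans-decalin | C=C[C@@H]1CC2(OCCO2)C[C@@H]3C(C)(C)CCC[C@@]13C | intermediate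
15 | vinyl ketone: 9α-ethenyl-4,4,10-trimethyl-trans-decalin-7-one | C=C[C@@H]1CC(=O)C[C@@H]2C(C)(C)CCC[C@@]12C | intermediate
16 | β-keto ester: methyl 9α-ethenyl-4,4,10-trimethyl-7-oxo-trans-decalin-8β-carboxylate (keto form) | C=C[C@@H]1[C@@H](C(=O)OC)C(=O)C[C@@H]2C(C)(C)CCC[C@@]12C | intermediate
17 | hydroxy ester: methyl 9α-ethenyl-7α-hydroxy-4,4,10-trimethyl-trans-decalin-8β-carboxylate | C=C[C@@H]1[C@@H](C(=O)OC)[C@H](O)C[C@@H]2C(C)(C)CCC[C@@]12C | intermediate
18 | mesylate: methyl 9α-ethenyl-7α-(methanesulfonyloxy)-4,4,10-trimethyl-trans-decalin-8β-carboxylate | C=C[C@@H]1[C@@H](C(=O)OC)[C@H](OS(C)(=O)=O)C[C@@H]2C(C)(C)CCC[C@@]12C | intermediate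
19 | selenide: methyl 9α-ethenyl-7β-(phenylselanyl)-4,4,10-trimethyl-trans-decalin-8β-carboxylate | C=C[C@@H]1[C@@H](C(=O)OC)[C@@H]([Se]c3ccccc3)C[C@@H]2C(C)(C)CCC[C@@]12C | intermediate
20 | selenoxide of 19 (configuration at Se not defined) | C=C[C@@H]1[C@@H](C(=O)OC)[C@@H]([Se](=O)c3ccccc3)C[C@@H]2C(C)(C)CCC[C@@]12C | intermediate
21 | methyl (1R,2S,4aR,8aS)-1-ethenyl-5,5,8a-trimethyl-1,2,4a,5,6,7,8,8a-octahydronaphthalene-2-carboxylate (Δ6, 8β-ester, 9α-vinyl) | C=C[C@@H]1[C@@H](C(=O)OC)C=C[C@@H]2C(C)(C)CCC[C@@]12C | intermediate
22 | methyl 4-hydroxybut-2-ynoate | COC(=O)C#CCO | starting material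
23 | methyl (Z)-4-hydroxy-3-iodobut-2-enoate | COC(=O)/C=C(\I)CO | intermediate
24 | B-alkyl-9-BBN: 9-[2-(8β-methoxycarbonyl-Δ6-decalin-9α-yl)ethyl]-9-borabicyclo[3.3.1]nonane derived from 21 | C1CCC2CCCC1B2CC[C@@H]3[C@@H](C(=O)OC)C=C[C@@H]4C(C)(C)CCC[C@@]34C | intermediate
25 | hydroxy diester: methyl (1R,2S,4aR,8aS)-1-[(3E)-3-(hydroxymethyl)-5-methoxy-5-oxopent-3-en-1-yl]-5,5,8a-trimethyl-1,2,4a,5,6,7,8,8a-octahydronaphthalene-2-carboxylate | COC(=O)/C=C(\CC[C@@H]1[C@@H](C(=O)OC)C=C[C@@H]2C(C)(C)CCC[C@@]12C)CO | intermediate
26 | methyl (1R,2S,4aR,8aS)-1-[(3E)-3-(acetoxymethyl)-5-methoxy-5-oxopent-3-en-1-yl]-5,5,8a-trimethyl-1,2,4a,5,6,7,8,8a-octahydronaphthalene-2-carboxylate (CNP0190145.1) | COC(=O)/C=C(\CC[C@@H]1[C@@H](C(=O)OC)C=C[C@@H]2C(C)(C)CCC[C@@]12C)COC(C)=O | target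

Total step count: 15. Longest linear sequence: 14 steps (steps 1–12, 14 and 15); step 13 makes the side-chain fragment.

Steps most likely to fail

Step 2. The tetrasubstituted enamine, crowded on nitrogen by the C4 methyl groups, may add too slowly to the β-substituted acceptor. Face selection may erode, and the aldol closure onto the doubly neopentyl C5 carbonyl may stall. Fallback, setting out from 1 and 4 and returning at 10: racemic 1 and 4 are joined by an acid-catalysed Robinson annulation (conc. H2SO4 cat., toluene, reflux with removal of water), which should give the racemic enone ester F1. Hydrogenation as in step 3 gives the racemic trans-keto ester F2. Preparative chromatography on a chiral stationary phase separates 10 from its antipode ent-10 F3, and the route resumes at 10.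

Step 11. Substitution at the hindered secondary carbon next to the ester-bearing C8 may be slow and give way to elimination towards C8. Incomplete facial selectivity in step 9 would also feed the wrong epimer into this step.

Step 14. Transmetalation of the alkylborane may be slow, so that protodeboronation or β-hydride elimination takes over. The aqueous base may also move the C6=C7 bond into conjugation with the C8 ester. Fallback, setting out from 21 (and 23) and returning at 25: hydroboration to 24 as in step 14 and oxidation with sodium perborate gives the primary alcohol F4, used at once because it can lactonise onto the C8 ester. Iodine, PPh3 and imidazole (Appel-type iodination) give the primary iodide F5. Zinc dust and LiCl in THF give the alkylzinc iodide F6. This is coupled without added base under Pd(PPh3)4 catalysis (Negishi coupling) with the TBS-protected iodoenoate F7, made from 23 with TBSCl and imidazole, to give the silyl ether F8. HF·pyridine in THF removes the silyl group and gives 25.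

Further compounds
F1 | step 2 | racemic enone ester (rac-9, relative configuration as 9) | COC(=O)C1CC(=O)C=C2C(C)(C)CCCC12C
F2 | step 2 | racemic trans-keto ester (rac-10, relative configuration as 10) | COC(=O)C1CC(=O)CC2C(C)(C)CCCC12C
F3 | step 2 | ent-10 | COC(=O)[C@H]1CC(=O)C[C@H]2C(C)(C)CCC[C@]12C
F4 | step 14 | primary alcohol: 9α-(2-hydroxyethyl) analogue of 21 | OCC[C@@H]1[C@@H](C(=O)OC)C=C[C@@H]2C(C)(C)CCC[C@@]12C
F5 | step 14 | primary iodide: 9α-(2-iodoethyl) analogue of 21 | ICC[C@@H]1[C@@H](C(=O)OC)C=C[C@@H]2C(C)(C)CCC[C@@]12C
F6 | step 14 | alkylzinc iodide from F5 | I[Zn]CC[C@@H]1[C@@H](C(=O)OC)C=C[C@@H]2C(C)(C)CCC[C@@]12C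
F7 | step 14 | methyl (Z)-4-[(tert-butyldimethylsilyl)oxy]-3-iodobut-2-enoate | COC(=O)/C=C(\I)CO[Si](C)(C)C(C)(C)C
F8 | step 14 | tert-butyldimethylsilyl ether of 25 | COC(=O)/C=C(\CC[C@@H]1[C@@H](C(=O)OC)C=C[C@@H]2C(C)(C)CCC[C@@]12C)CO[Si](C)(C)C(C)(C)C
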